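(The earlier runs and the new flask are simulated with made-up constants, noise included.)

The ratio of coupling partner to starting material in flask gamma is 105%, and that ration is the partner's whole budget, counted in fractions of the starting material charged.

| flask | starting material | second substrate | coupling partner | free catalyst | temperature | remark | time |
|---|---|---|---|---|---|---|---|
| south-east | 0.050 M | 0.025 M | 0.0525 M | 2.5 mM | 20 °C | run made earlier |  |
| north-west | 0.050 M | 0.025 M | 0.0525 M | 10 mM | 50 °C | run made earlier |  |
| north-east | 0.10 M | 0.025 M | 0.0525 M | 5 mM | 20 °C | run made earlier |  |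
| eta | 0.050 M | 0.0250 M | 0.0525 M | 5.0 mM | 25 °C |  | 4.0 h |
| gamma | 0.050 M | 0.0250 M | 0.0525 M | 5.0 mM | 50 °C |  | 4.0 h |
| zeta | 0.050 M | 0.0250 M | 0.0525 M | 5.0 mM |  | at 75 °C until 50 min, from then on at 25 °C | 4.0 h |
| epsilon | 0.050 M | 0.0250 M | 0.0525 M | 5.0 mM | 75 °C |  | 4.0 h |

south-east run (percent of the starting material charged)

| time / h | target / % | starting material / % |
|---|---|---|
| 0.417 | 4.7 | 94.4 |
| 1.00 | 10.9 | 88.2 |
| 2.00 | 19.7 | 79.3 |
| 3.00 | 26.4 | 72.8 |

north-west run (percent of the starting material charged)

| time / min | target / % | starting material / % |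
|---|---|---|
| 8.00 | 43.1 | 54.0 |
| 20.0 | 70.1 | 26.2 |
| 40.0 | 77.1 | 16.2 |
| 50.0 | 78.5 | 15.3 |

north-east run (percent of the starting material charged)

| time / h | target / % | starting material / % |
|---|---|---|
| 0.250 | 6.2 | 92.6 |
| 0.667 | 14.1 | 85.0 |
| 1.33 | 23.5 | 75.8 |
| 3.00 | 35.3 | 62.9 |

(scatter of a reading: 0.3 percentage points)



- which flask leads in amount of target, in percent of the starting material charged ("all alike" within 1.5 percentage points) (eta / gamma / zeta / epsilon / all alike)
- how much target is there at the end, in percent of the starting material charged: eta
- how much target is there at the end, in percent of the starting material charged: gamma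
- how much target is there at the end, in percent of the starting material charged: zeta
- how much target is there at the end, in percent of the starting material charged: epsilon

I asked which numbers I had to know well for gamma, the flask at the temperature of the north-west run. Time hardly mattered. The north-west run gained 1.4 percentage points in its last 10.0 min with 15.3% of its starting material still unconverted, and gamma's 4.0 h is longer than 100 min, that run's span stretched for half the catalyst. Temperature needed no correction, because gamma's 50 °C matches the north-west 50 °C.

The north-west run read 0.338: this is the waste ratio, the ration not turned into target per unit of target, a selectivity factor. I assumed that coupling scales with catalyst and that the partner's loss does not, so the catalyst charge entered my reckoning through the waste ratio. Left unscaled, gamma stays at 78.5%, and scaling takes off 16 points. A point of ration, by comparison, is worth 0.597 of a point of target. So gamma's waste ratio became 0.675, and I reckoned its target at 62.7%.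

The forecast differed from my reckoning. It gave eta 57%, gamma 74%, zeta 67% and epsilon 60%, with gamma leading, and it read the north-west stall as “a temperature-dependent ceiling (equilibrium) or catalyst death”.

The flasks gave eta 61.7%, gamma 67.0%, zeta 59.6% and epsilon 59.6%, so gamma led.

    second substrate + free catalyst ⇌ catalyst intermediate B (K = 43.3 M⁻¹, k = 4.41 M⁻¹ min⁻¹, Ea = 49.0 kJ mol⁻¹, ΔH = −90.0 kJ mol⁻¹)
    coupling partner + catalyst intermediate B → free catalyst + second product (k = 0.968 M⁻¹ min⁻¹, Ea = 46.0 kJ mol⁻¹)
    coupling partner + catalyst intermediate A → free catalyst + target (k = 17.5 M⁻¹ min⁻¹, Ea = 47.0 kJ mol⁻¹)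
    2 coupling partner → self-condensation product (k = 0.0781 M⁻¹ min⁻¹, Ea = 64.0 kJ mol⁻¹)
    starting material + free catalyst ⇌ catalyst intermediate A (K = 46.9 M⁻¹, k = 2.40 M⁻¹ min⁻¹, Ea = 46.0 kJ mol⁻¹, ΔH = 0 kJ mol⁻¹)
    second substrate + catalyst intermediate A → spent catalyst (k = 0.135 M⁻¹ min⁻¹, Ea = 55.0 kJ mol⁻¹)
    (constants at 25 °C)

Gamma's waste ratio came to 0.567 against my 0.675. At its end gamma held 0% of its coupling partner and 24.8% of its starting material, so the partner, though charged in excess, was the limiting reagent. I applied the same reckoning to a neighbour of zeta charged with 0.020 M of catalyst. Zeta's waste ratio of 0.762, divided by the catalyst factor 4.00, gives 0.190 and so a target of 88.2%. That neighbour gave 81.8%.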